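**Plan**

- Retrosynthesis: the free phenols come from benzyl ethers; the C3 acetate / C5 hydroxyl pair comes from one cyclic orthoacetate (a 2-methoxy-2-methyl-1,3-dioxane) spanning O3 and O5. Both aryl–CH2 bonds (C1–aryl and C7–aryl) are then cut together, giving a 4,6-divinyl-1,3-dioxane and two molecules of O-benzyl-4-bromoguaiacol.
- The divinyl diol is cut at C1–C2 and C6–C7 back to (2R,4R)-1,2:4,5-diepoxypentane, and this to 1,5-dichloropentane-2,4-dione.
- Forward: C5 diketone → anti diol → diepoxide → C7 diene diol → dioxane orthoester ring → both guaiacyl rings attached in one pot (one diene, two molecules of aryl bromide) and the dioxane ring opened to the monoacetate → debenzylation.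
- Enabling feature: the C2 axis through C4 of the 1,7-diarylheptane-3,5-diol core. It makes C1/C7, the two aryl rings and O3/O5 pairwise equivalent, so one three-component coupling builds both aryl–CH2 bonds and the dioxane ring can open to only one monoacetate.
- Stereochemistry: both carbinol centres are set in step 1 by catalyst-controlled asymmetric hydrogenation (anti, 2R,4R) and are not touched again. The change to 3S,5S in the target is only a change in CIP priorities.

Key step: step 6

Assumption: 1,5-dichloropentane-2,4-dione is taken as a catalogue compound, and the (S)-BINAP ligand is assigned to the 2R,4R diol by analogy with the hydrogenation of 4-chloro-3-oxobutanoates (the mirror-image ligand would be used if the sense proved opposite).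

**Route**

Step 1
Reactants: 1 1,5-dichloropentane-2,4-dione
Product: 2 (2R,4R)-1,5-dichloropentane-2,4-diol
Conditions: H2 (80 bar), [RuCl2((S)-BINAP)]2·NEt3 (0.2 mol%), MeOH, 80–100 °C; recrystallisation
Reagents that add atoms: none
Why: Noyori asymmetric hydrogenation of a 1,3-diketone, in which the neighbouring carbonyl and then the first-formed hydroxyl chelate ruthenium so that the (S)-BINAP ligand should control hydride delivery at both carbonyls and set both centres as R (anti diol), any meso diol being removed by crystallisation.

Step 2
Reactants: 2 (2R,4R)-1,5-dichloropentane-2,4-diol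
Product: 3 (2R,4R)-1,2:4,5-diepoxypentane
Conditions: KOH (powdered, 4 equiv), Et2O, 0 °C to rt
Reagents that add atoms: none
Why: Twofold intramolecular Williamson etherification (chlorohydrin-to-epoxide closure), in which each alkoxide displaces chloride at the adjacent primary carbon so that neither carbinol stereocentre is involved.

Step 3
Reactants: 3 (2R,4R)-1,2:4,5-diepoxypentane
Product: 4 (3R,5R)-hepta-1,6-diene-3,5-diol
Conditions: Me3SI (6.5 equiv), n-BuLi (6 equiv), THF, −10 °C to rt; then H2O
Reagents that add atoms: trimethylsulfonium iodide, C[S+](C)C.[I-]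
Why: One-carbon homologation of terminal epoxides to allylic alcohols with excess dimethylsulfonium methylide, which opens each oxirane at its CH2 terminus and then, through ylide-mediated elimination of dimethyl sulfide from the γ-oxido sulfonium salt, leaves a vinyl group while the carbinol centres stay untouched.

Step 4
Reactants: 4 (3R,5R)-hepta-1,6-diene-3,5-diol
Product: 5 (4R,6R)-4,6-diethenyl-2-methoxy-2-methyl-1,3-dioxane
Conditions: MeC(OMe)3 (1.5 equiv), PPTS (2 mol%), CH2Cl2, rt; Et3N, evaporation
Reagents that add atoms: trimethyl orthoacetate, CC(OC)(OC)OC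
Why: Acid-catalysed orthoester exchange closes the six-membered cyclic orthoacetate at room temperature, far below the temperature of a Johnson–Claisen rearrangement, and since exchanging the two substituents on the orthoester carbon is undone by the C2 rotation of the trans-4,6-disubstituted ring, that carbon is not a stereocentre and one compound should form.

Step 5
Reactants: 6 4-bromo-2-methoxyphenol
Product: 7 1-(benzyloxy)-4-bromo-2-methoxybenzene
Conditions: BnBr (1.1 equiv), K2CO3 (1.5 equiv), acetone, reflux
Reagents that add atoms: benzyl bromide, BrCc1ccccc1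
Why: Williamson ether synthesis (SN2 O-benzylation of the phenoxide), which masks the phenol so that the bromide enters the coupling as a neutral aryl ether that can be unmasked at the end by hydrogenolysis.

Step 6
Reactants: 5 (4R,6R)-4,6-diethenyl-2-methoxy-2-methyl-1,3-dioxane; 7 1-(benzyloxy)-4-bromo-2-methoxybenzene (two molecules)
Product: 10 (3S,5S)-1,7-bis[4-(benzyloxy)-3-methoxyphenyl]-5-hydroxyheptan-3-yl acetate, via bis(9-BBN) dialkylborane 8 (not isolated), via diaryl cyclic orthoester 9 (not isolated)
Conditions: 9-BBN dimer (1.2 equiv), THF, 0 °C to rt; then 7 (2.3 equiv), Pd(dppf)Cl2·CH2Cl2 (5 mol%), 3 M aq NaOH (6 equiv), THF, 65 °C; then aq AcOH to pH 4, rt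
Reagents that add atoms: water, O; 1-(benzyloxy)-4-bromo-2-methoxybenzene (second molecule of 7), COc1cc(Br)ccc1OCc1ccccc1
Why: 9-BBN adds to each terminal vinyl group with boron on CH2 (anti-Markovnikov, reinforced by the allylic ring oxygen), hydroxide turns the two primary alkylboranes into borates, and each transmetalates to an arylpalladium bromide formed by oxidative addition of one molecule of 7 to zerovalent palladium, after which reductive elimination joins the former vinyl CH2 to the bromine-bearing ring carbon, so that one diene and two molecules of the aryl bromide are united in one pot (a B-alkyl Suzuki–Miyaura coupling, the closest known reaction type, run at both ends of one substrate). No ring is closed and no stereocentre is formed, since C4 and C6 of the dioxane are spectators and keep their configuration. The step needs regioselective hydroboration at the terminal carbon, secured by the bulk of 9-BBN on a monosubstituted alkene, and coupling faster than β-hydride elimination, secured by the primary alkyl groups and the wide-bite-angle dppf ligand. The base-stable 2-methoxy-2-methyl-1,3-dioxane ring shields both oxygens, so no ester is exposed to hydroxide during the coupling. On mild acidification the ring loses methanol to a 2-methyl-1,3-dioxan-2-ylium ion, which adds water and opens to the hydroxy acetate, and because the two ring oxygens of this ion are exchanged by the C2 axis either opening gives the same monoacetate.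

Step 7
Reactants: 10 (3S,5S)-1,7-bis[4-(benzyloxy)-3-methoxyphenyl]-5-hydroxyheptan-3-yl acetate
Product: 11 (3S,5S)-5-hydroxy-1,7-bis(4-hydroxy-3-methoxyphenyl)heptan-3-yl acetate
Conditions: H2 (1 atm), Pd/C (10%), EtOAc, rt
Reagents that add atoms: none
Why: Catalytic hydrogenolysis of the two aryl benzyl ethers over palladium on carbon under neutral conditions should leave the secondary acetate, the free alcohol and both stereocentres unchanged, and a 1,3-acetyl shift would be degenerate because the diol core is C2-symmetric.

**Compound list**

1 | 1,5-dichloropentane-2,4-dione | ClCC(=O)CC(=O)CCl | starting material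
2 | (2R,4R)-1,5-dichloropentane-2,4-diol | ClC[C@H](O)C[C@@H](O)CCl | intermediate
3 | (2R,4R)-1,2:4,5-diepoxypentane [(2R,2'R)-2,2'-methylenebis(oxirane)] | C1O[C@@H]1C[C@@H]1CO1 | intermediate
4 | (3R,5R)-hepta-1,6-diene-3,5-diol | C=C[C@H](O)C[C@@H](O)C=C | intermediate
5 | (4R,6R)-4,6-diethenyl-2-methoxy-2-methyl-1,3-dioxane | C=C[C@H]1C[C@H](C=C)OC(C)(OC)O1 | intermediate
6 | 4-bromo-2-methoxyphenol | COc1cc(Br)ccc1O | starting material
7 | 1-(benzyloxy)-4-bromo-2-methoxybenzene | COc1cc(Br)ccc1OCc1ccccc1 | intermediate
8 | (4S,6S)-4,6-bis[2-(9-borabicyclo[3.3.1]nonan-9-yl)ethyl]-2-methoxy-2-methyl-1,3-dioxane | COC1(C)O[C@@H](CCB2C3CCCC2CCC3)C[C@H](CCB2C3CCCC2CCC3)O1 | intermediate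
9 | (4S,6S)-4,6-bis{2-[4-(benzyloxy)-3-methoxyphenyl]ethyl}-2-methoxy-2-methyl-1,3-dioxane | COc1cc(CC[C@H]2C[C@H](CCc3ccc(OCc4ccccc4)c(OC)c3)OC(C)(OC)O2)ccc1OCc1ccccc1 | intermediate
10 | (3S,5S)-1,7-bis[4-(benzyloxy)-3-methoxyphenyl]-5-hydroxyheptan-3-yl acetate | COc1cc(CC[C@H](O)C[C@H](CCc2ccc(OCc3ccccc3)c(OC)c2)OC(C)=O)ccc1OCc1ccccc1 | intermediate
11 | (3S,5S)-5-hydroxy-1,7-bis(4-hydroxy-3-methoxyphenyl)heptan-3-yl acetate | COc1cc(CC[C@H](O)C[C@H](CCc2ccc(O)c(OC)c2)OC(C)=O)ccc1O | target

**Count and risks**

Total steps: 7. Longest linear sequence: 6 steps (steps 1, 2, 3, 4, 6, 7).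

Steps most likely to fail:

Step 6. The borane may attack or open the orthoester ring before the coupling, or the twofold coupling may stall after one arm through protodeboronation or β-hydride elimination. The fallback sets out from 5. A twofold Mizoroki–Heck arylation with two molecules of 7 (Pd(OAc)2, P(o-tol)3, K2CO3, DMF, 100 °C) would give the distyryl orthoester (4R,6R)-4,6-bis{(E)-2-[4-(benzyloxy)-3-methoxyphenyl]ethenyl}-2-methoxy-2-methyl-1,3-dioxane F1 with no borane present. Diimide generated from 2-nitrobenzenesulfonohydrazide and Et3N (CH2Cl2, rt) should then saturate both styrene double bonds without hydrogenolysis of the allylic C–O bonds or the benzyl ethers. This comes back to the route at 9, which aqueous acetic acid opens to 10 as before.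

Step 4. The acid- and moisture-labile allylic orthoester may open prematurely during isolation, or ring closure may stop at acyclic mixed orthoesters. The fallback sets out from 4 and carries the diol through the coupling as an acetonide. 2,2-Dimethoxypropane and PPTS would give (4R,6R)-4,6-diethenyl-2,2-dimethyl-1,3-dioxane F2. 9-BBN would give the dialkylborane (4S,6S)-4,6-bis[2-(9-borabicyclo[3.3.1]nonan-9-yl)ethyl]-2,2-dimethyl-1,3-dioxane F3 (not isolated), which is coupled with two molecules of 7 under the conditions of step 6 without the acid treatment to give (4S,6S)-4,6-bis{2-[4-(benzyloxy)-3-methoxyphenyl]ethyl}-2,2-dimethyl-1,3-dioxane F4. Aqueous acetic acid at 40 °C would free the diol (3S,5S)-1,7-bis[4-(benzyloxy)-3-methoxyphenyl]heptane-3,5-diol F5. Only then would MeC(OMe)3 with catalytic camphorsulfonic acid form the cyclic orthoester in the flask, so the route is rejoined at 9, which aqueous acetic acid opens to 10.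

Step 3. Homologation may be incomplete at one of the two oxiranes, simple ring opening may compete, and the small water-soluble diol may be lost on isolation. The fallback sets out from 3. (Phenylselanyl)methyllithium (from bis(phenylselanyl)methane and n-BuLi, THF, −78 °C) would open both oxiranes at CH2 to give the non-volatile (3R,5R)-1,7-bis(phenylselanyl)heptane-3,5-diol F6. Oxidation with H2O2 to the bis-selenoxide (3R,5R)-1,7-bis(benzeneseleninyl)heptane-3,5-diol F7 (not isolated), followed by syn-elimination on warming with diisopropylamine, would form both vinyl groups and come back to the route at 4.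

**Further compounds**

F1 | step 6 | (4R,6R)-4,6-bis{(E)-2-[4-(benzyloxy)-3-methoxyphenyl]ethenyl}-2-methoxy-2-methyl-1,3-dioxane | COc1cc(/C=C/[C@H]2C[C@H](/C=C/c3ccc(OCc4ccccc4)c(OC)c3)OC(C)(OC)O2)ccc1OCc1ccccc1
F2 | step 4 | (4R,6R)-4,6-diethenyl-2,2-dimethyl-1,3-dioxane | C=C[C@H]1C[C@H](C=C)OC(C)(C)O1
F3 | step 4 | (4S,6S)-4,6-bis[2-(9-borabicyclo[3.3.1]nonan-9-yl)ethyl]-2,2-dimethyl-1,3-dioxane | CC1(C)O[C@@H](CCB2C3CCCC2CCC3)C[C@H](CCB2C3CCCC2CCC3)O1
F4 | step 4 | (4S,6S)-4,6-bis{2-[4-(benzyloxy)-3-methoxyphenyl]ethyl}-2,2-dimethyl-1,3-dioxane | COc1cc(CC[C@H]2C[C@H](CCc3ccc(OCc4ccccc4)c(OC)c3)OC(C)(C)O2)ccc1OCc1ccccc1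
F5 | step 4 | (3S,5S)-1,7-bis[4-(benzyloxy)-3-methoxyphenyl]heptane-3,5-diol | COc1cc(CC[C@H](O)C[C@@H](O)CCc2ccc(OCc3ccccc3)c(OC)c2)ccc1OCc1ccccc1
F6 | step 3 | (3R,5R)-1,7-bis(phenylselanyl)heptane-3,5-diol | c1ccccc1[Se]CC[C@H](O)C[C@@H](O)CC[Se]c1ccccc1
F7 | step 3 | (3R,5R)-1,7-bis(benzeneseleninyl)heptane-3,5-diol (mixture at selenium) | O=[Se](c1ccccc1)CC[C@H](O)C[C@@H](O)CC[Se](=O)c1ccccc1
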